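The data were computed with constants of no real substance.

- A leftover opens the case. In teal, target reads 30.5% on average between 5.00 min and 8.00 min, and the other 69.5% of the charge stays out of target. A flat curve with that much left over reads as a ceiling (thermodynamic control).

| setting | red | teal | blue | alder | birch | maple | cedar |
|---|---|---|---|---|---|---|---|
| substrate | 17 mM | 38 mM | 25 mM | 25 mM | 25 mM | 25 mM | 25 mM |
| free catalyst | 13 µM | 13 µM | 26 µM | 13 µM | 13 µM | 13 µM | 13 µM |
| temperature | 36 °C | 61 °C | 36 °C | 55 °C | 25 °C | 40 °C | 70 °C |
| remark | run made earlier | run made earlier | run made earlier |  |  |  |  |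
| time |  |  |  | 8.0 min | 8.0 min | 8.0 min | 8.0 min |

- red (time / min: target / %): 2.50: 3.6; 6.00: 7.5; 8.00: 8.2; 12.0: 10.9; 15.0: 11.0; 20.0: 12.5
- teal (time / min: target / %): 0.667: 13.0; 1.00: 17.9; 1.33: 20.7; 2.50: 27.4; 3.00: 29.0; 5.00: 30.7; 8.00: 30.4
- blue (time / min: target / %): 1.50: 2.3; 5.00: 6.9; 10.0: 9.5; 15.0: 10.7; 20.0: 12.2

(standard deviation of a reading: 0.3 percentage points)

- the best flask by amount of target, in percent of the substrate charged; "all alike" if 1.5 percentage points covers them all (alder / birch / maple / cedar / all alike)
- amount of target at the end, in percent of the substrate charged, alder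
- amount of target at the end, in percent of the substrate charged, birch
- amount of target at the end, in percent of the substrate charged, maple
- amount of target at the end, in percent of the substrate charged, cedar



- Red and blue test the charges. At 20.0 min, red reads 12.5% and blue 12.2%, a gap of 0.3 percentage points against a scatter of 0.3 points, though blue holds twice the free catalyst and a different c substrate.
- The percent curve thus reads as first order in c substrate, with c free catalyst at order zero within the scatter.
- Temperature must be known well: teal at 61 °C reads 30.5%, higher than the 12.5% of red at 36 °C, though teal differs in substrate too. Time matters where the flask is still climbing.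
- Blue's readings at 10.0 min and 20.0 min give a ceiling of 13.3% and a relaxation constant of 0.126 /min. Teal's reading at 1.00 min gives 0.882 /min.
- The ratio of target to the rest at the ceiling then yields the ceiling enthalpy, the slope of its logarithm against inverse temperature: 36.3 kJ/mol. The relaxation constants give an apparent activation energy of 66.9 kJ/mol.
- My reckoning for cedar: the ceiling is 38.3%, and the relaxation constant times the time is 13.3, far above one, so cedar should stand at its ceiling.
- My reckoning for birch: the ceiling is 8.33%, but the same product is 0.385, below one (kinetic control), which gives 2.66%.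
- The forecast names cedar best, with alder 25.5%, birch 2.8%, maple 11.9% and cedar 38%. Its ground: “This points to an equilibrium ceiling, not catalyst death.”
- The flasks give alder 26.0%, birch 2.98%, maple 11.9% and cedar 38.8%, and the best is cedar.

    substrate ⇌ target (K = 0.960, k = 0.00987 /s, Ea = 91.0 kJ/mol, ΔH = 47.0 kJ/mol)
    isomer of the product A + free catalyst ⇌ isomer of the product B + free catalyst, rate k2*[free catalyst]*[isomer of the product A] forward; the back reaction follows from the equilibrium constant (K = 0.860, k = 690 /M/s, Ea = 39.0 kJ/mol, ΔH = 25.0 kJ/mol)
    target ⇌ isomer of the product A (K = 0.360, k = 0.00446 /s, Ea = 99.0 kJ/mol, ΔH = −80.0 kJ/mol)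
    substrate + free catalyst → spent catalyst (k = 0.353 /M/s, Ea = 48.0 kJ/mol)
    (constants at 70 °C)

- The neighbour repeats birch at 50 °C. The ceiling enthalpy puts its reckoned ceiling at 22.0%. Its reckoned relaxation constant times the time is 3.11, above one, so the reckoning gives 21.0%. The neighbour gives 21.6%, a gap of 0.60 points. At the end, 75% of the neighbour's charged substrate is still there, unbound.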